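Count the free partner first.

the same everywhere: starting material 0.010 M (fed, over 30 min)

| run | partner | protic impurity | remark | time |
|---|---|---|---|---|
| south-east | 0.70 equiv | 2 mM | the very flask that is asked about, followed so far |  |
| west | 1.4 equiv | 2 mM | run made earlier |  |
| flask | 0.700 equiv | 2.00 mM |  | 10 d |

| run | time / d | starting material / % | product / % |
|---|---|---|---|
| south-east | 0.250 | 76.8 | 22.5 |
| south-east | 0.833 | 76.3 | 23.9 |
| south-east | 1.25 | 76.8 | 24.0 |
| south-east | 2.00 | 77.0 | 23.7 |
| south-east | 3.00 | 76.0 | 24.7 |
| south-east | 4.00 | 77.0 | 23.7 |
| west | 1.25 | 53.9 | 46.8 |
| west | 2.50 | 53.0 | 46.3 |
| west | 4.00 | 52.7 | 46.8 |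
| west | 5.00 | 53.6 | 46.8 |
| west | 6.00 | 53.4 | 46.2 |
| west | 8.00 | 53.0 | 47.0 |

(readings scatter by 0.5 percentage points)

* which holds at 10 d: what has brought the reaction to rest, or that it has not come to rest (the partner has run out first / all of the starting material has reacted / forward and back rates have come level / it is still moving)
* part of the starting material gone at 10 d
* the product standing at 10 d, as a percentage of the starting material charged

- the reaction counts as stopped when no species that holds the starting material changes by six tenths of a point or more over the second half of the time

1. Time. By hand, more time adds product while the reaction moves. South-east product goes from 23.9% at 0.833 d to 23.7% at 4.00 d, and a reading scatters by 0.5 percentage points. Treat the south-east flask as resting, and expect the same state at 10 d.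

2. Dosing. Both runs were fed over 30 min, so they do not test it. Keep it out of the reckoning, which describes a resting state.

3. Impurity. Assume it takes partner one to one. That leaves n = 0.500 equiv of partner for the starting material in the south-east flask.

4. Partner. By hand, using up n would give 50.0% product, but the south-east flask reads 23.7%. So free partner b remains: charge less impurity less product, 0.263 equiv there and 0.730 equiv in the west run.

5. Logarithms. Write lg for the logarithm to base ten. Define Q, the equilibrium constant in units of this charge, as c(product)/c(starting material) per equivalent of free partner, so lg(product/starting material) = lg Q + lg b. The south-east run gives lg Q = 0.0683 and the west run 0.0845. With the impurity ignored they give −0.177 and −0.0207. Take Q = 1.19, so lg Q = 0.0764.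

6. Reckoning. Let x be the part converted, with b = n − x. Solving x/(1 − x) = Q·b gives x = 23.8% for the south-east flask at 10 d.

7. Forecast. It says forward and back rates have come level, with 23.6% gone and 23.8% product, K being “the same value in both runs”; its conversion lies 0.2 points below mine.

8. Result. At 10 d the south-east flask stands thus: forward and back rates have come level, with 23.9% gone and 23.9% product.

    partner + protic impurity → quenched reagent (k = 1000 L mol⁻¹ h⁻¹)
    starting material + partner ⇌ product (K = 120 L mol⁻¹, k = 62.0 L mol⁻¹ h⁻¹)

At 10.0 d in the south-east flask, partner stands at 37.3% of its own charge, or 0.261 equiv, and Q times that gives 0.312; product over starting material in that flask is 0.314. Now charge 2.80 equiv of partner and hold the rest. Then n = 2.60, the same solution gives x = 69.4%, and lg(product/starting material) = 0.356. That neighbouring flask ends with 69.6% product and 30.4% starting material.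

All runs were generated by integration from invented constants; the scatter is artificial.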